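Readings and results were computed on assumed constants, and the scatter is random.

Take the easy step first, since you asked for a quick number. If each Q or J that reacts takes one D, then D, the limiting reagent, can turn 30.0% of the racemate charged in your flask, and I call that part its ceiling.

common to all: X 12 mM
- Saturday's: Q 0.16 M; J 0.16 M; D 0.144 M; run made earlier
- Friday's: Q 0.36 M; J 0.36 M; D 0.144 M; run made earlier
- Tuesday's: Q 0.24 M; J 0.24 M; D 0.072 M; run made earlier
- flask: Q 0.24 M; J 0.24 M; D 0.144 M; time 2.5 d

- Saturday's (time / h: J / %, Q / %): 4.00: 47.8, 46.0; 6.00: 47.5, 44.2; 10.0: 46.4, 41.4; 20.0: 42.8, 36.4; 30.0: 41.7, 33.6; 50.0: 38.7, 28.7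
- Friday's (time / h: J / %, Q / %): 3.00: 49.1, 48.0; 10.0: 47.2, 42.8; 15.0: 46.8, 41.6; 25.0: 44.3, 39.6; 40.0: 43.2, 38.1; 50.0: 44.0, 37.7
- Tuesday's (time / h: J / %, Q / %): 10.0: 48.2, 47.0; 20.0: 47.0, 44.2; 30.0: 45.7, 42.6; 40.0: 46.0, 41.5; 50.0: 44.7, 41.4

(readings scatter by 0.5 percentage points)

- whether the excess of J over Q among what is left of the two reaches 90% by 2.5 d (yes / no)
- the highest excess of J over Q among what is left of the two up to 2.5 d

The runs support this. Friday's had reacted 18.3% at 50.0 h against a ceiling of 20.0%. Saturday's stood at 32.6% against 45.0%, so a ceiling need not be reached in time.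

Now read g, the gap J minus Q per part of the charge reacted. The last readings of the three runs, pooled, give 0.302, a reading built on values that scatter by 0.5 percentage points. If a part c has reacted, the gap is g times c and what is left is one minus c, and the excess is their ratio. At the ceiling that gives 13.0%, the ceiling excess.

So my own answer is no, with a top somewhat under 13.0%, which lies far below 90%. Your forecast also says no, and it names a top of 11.5%, under my figure, on the ground that some D stays unused at the end of the time, “meaning about 26–27% conversion”.

    2 X ⇌ E, settled at all times (K = 240 M⁻¹)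
    D + X + Q → X + Z (k = 43.0 M⁻² h⁻¹)
    D + X + J → X + G (k = 23.0 M⁻² h⁻¹)
    Z ⇌ G (k = 0.150 h⁻¹)
    X ⇌ L (K = 1.40, k = 0.850 h⁻¹)

The flask tops out at 9.70%, so the answer is no and your 11.5% held within its margin. At 2.50 d it has reacted 27.1% of the charge and 9.6% of its D is still there, while the turning of Z into G changes the excess by nothing. That top lies below the ceiling excess of 13.0%. The neighbour charged with 0.058 M of D has a ceiling of 12.1%, and g puts its ceiling excess at 4.16%; its top falls below that, at 3.64%.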